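**Plan**

- Retrosynthesis: the two ring A phenols go back to methyl ethers and the ring B acetyl group to a late C-acylation. Ring B is then cut at three bonds: C1–C2, C3–C4 and C1–C6, where C1 is the ring B carbon between the arylmethyl-bearing carbon C2 and the CMe2 carbon C6.
- This leads to a four-carbon cyclobutenone and a two-carbon silyl ynol ether that already carries ring A.
- Enabling feature: ring B is a cyclohexane-1,3,5-trione in which the carbon between two oxygenated carbons is quaternary (two methyl groups). Its bis enol ether is a 6,6-dimethylcyclohexa-2,4-dienone that cannot tautomerise to a phenol, which is what a 4,4-dimethylcyclobutenone gives when its vinylketene is trapped by a heteroatom-substituted alkyne.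
- Forward, ring A is bought as 2,4,6-trimethoxyacetophenone. Its acetyl group becomes the CH2CO2Me arm, a new acetyl group is added and masked as a silyl enol ether, and the ester is homologated to the siloxyalkyne. The cyclobutenone comes in one step from isobutyryl chloride and ethoxyacetylene.
- Ring B is closed in one thermal operation. The trione and the aryl ketone are unveiled together, the free ring B carbon is C-acetylated, and the two ethers flanking the aryl ketone are cleaved.
- Stereochemistry: the target has no stereocentre and no stereogenic double bond, so none has to be set.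

Key step: step 6

Assumption: ring B is an enolised triketone; its keto and enol tautomers are treated as one compound and are written in the tautomer that matches the target drawing.

**Route**

Step 1
Reactants: 1 isobutyryl chloride; 2 ethoxyacetylene
Product: 4 3-ethoxy-4,4-dimethylcyclobut-2-en-1-one, via dimethylketene 3 (not isolated)
Conditions: Et3N, MeCN, 0 °C → rt
Reagents that add atoms: none
Why: Dehydrochlorination of 1 gives dimethylketene 3, which undergoes the ketene–alkoxyalkyne [2+2] cycloaddition with its carbonyl carbon bonding to the unsubstituted, nucleophilic alkyne carbon; holding the mixture at or below room temperature with 2 as the limiting partner should keep 4 from opening and taking up a second alkyne.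

Step 2
Reactants: 5 2,4,6-trimethoxyacetophenone
Product: 6 methyl 2-(2,4,6-trimethoxyphenyl)acetate
Conditions: PhI(OAc)2, H2SO4, MeOH/HC(OMe)3, rt → 50 °C
Reagents that add atoms: methanol, CO
Why: Oxidative 1,2-aryl migration of an aryl methyl ketone (the trivalent-iodine counterpart of the Tl(NO3)3 rearrangement), in which the enol ether is attacked at its methylene carbon by the iodine reagent and the very electron-rich aryl group shifts as iodobenzene leaves, giving an ortho ester that is worked up to the methyl arylacetate.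

Step 3
Reactants: 6 methyl 2-(2,4,6-trimethoxyphenyl)acetate
Product: 7 methyl 2-(3-acetyl-2,4,6-trimethoxyphenyl)acetate
Conditions: AcOH, (CF3CO)2O, H3PO4 (cat.), CH2Cl2, 0 °C → rt
Reagents that add atoms: acetic acid, CC(=O)O
Why: Friedel–Crafts acylation by the mixed acetic trifluoroacetic anhydride at one of the two equivalent free ring positions; the metal-free conditions should leave the ortho ethers intact, and the first acetyl group slows a second acylation.

Step 4
Reactants: 7 methyl 2-(3-acetyl-2,4,6-trimethoxyphenyl)acetate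
Product: 8 methyl 2-[2,4,6-trimethoxy-3-[1-(triisopropylsilyloxy)ethenyl]phenyl]acetate
Conditions: i-Pr3SiOTf, Et3N, CH2Cl2, 0 °C → rt
Reagents that add atoms: triisopropylsilyl trifluoromethanesulfonate, CC(C)[Si](OS(=O)(=O)C(F)(F)F)(C(C)C)C(C)C
Why: Soft enolisation (silyl triflate and amine) converts the methyl ketone into a bulky silyl enol ether, which hides the enolisable carbonyl group from the lithium reagents of step 5 and is later removed by the same fluoride that unveils ring B; any silyl ketene acetal of the ester reverts to the ester on aqueous work-up.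

Step 5
Reactants: 8 methyl 2-[2,4,6-trimethoxy-3-[1-(triisopropylsilyloxy)ethenyl]phenyl]acetate
Product: 11 triisopropyl[[3-[2,4,6-trimethoxy-3-[1-(triisopropylsilyloxy)ethenyl]phenyl]prop-1-yn-1-yl]oxy]silane, via lithium dibromoenolate 9 (not isolated), via lithium ynolate 10 (not isolated)
Conditions: CH2Br2, LiTMP (lithium 2,2,6,6-tetramethylpiperidide), THF, −78 °C; LiN(SiMe3)2, −78 °C; n-BuLi, −78 → 0 °C; i-Pr3SiCl, −78 °C → rt
Reagents that add atoms: dibromomethane, BrCBr; chlorotriisopropylsilane, CC(C)[Si](Cl)(C(C)C)C(C)C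
Why: Kowalski ester homologation intercepted at the ynolate, in which LiCHBr2 adds to the ester, dibromoenolate 9 undergoes bromine–lithium exchange and 1,2-shift of the arylmethyl group to ynolate 10, and the bulky silyl chloride silylates at oxygen to give the isolable silyl ynol ether.

Step 6
Reactants: 4 3-ethoxy-4,4-dimethylcyclobut-2-en-1-one; 11 triisopropyl[[3-[2,4,6-trimethoxy-3-[1-(triisopropylsilyloxy)ethenyl]phenyl]prop-1-yn-1-yl]oxy]silane
Product: 15 5-ethoxy-6,6-dimethyl-3-(triisopropylsilyloxy)-2-[[2,4,6-trimethoxy-3-[1-(triisopropylsilyloxy)ethenyl]phenyl]methyl]cyclohexa-2,4-dien-1-one, via vinylketene 12 (not isolated), via vinylcyclobutenone 13 (not isolated), via dienylketene 14 (not isolated)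
Conditions: 4 (2 equiv, added in portions), toluene (about 1 M in 11), 80 → 110 °C, sealed vessel, argon
Reagents that add atoms: none
Why: Heating opens 4 by 4π electrocyclic ring opening to vinylketene 12, whose ketene carbonyl carbon is attacked by the arylmethyl-bearing carbon of ynol ether 11 in a regioselective [2+2] cycloaddition to vinylcyclobutenone 13; a second 4π opening gives dienylketene 14, and a thermal disrotatory 6π electrocyclisation between the ketene carbon and the dimethyl-substituted diene terminus closes ring B. The closest known reaction type is the Danheiser benzannulation of cyclobutenones with siloxyalkynes in its arrested form, known for alkoxycyclobutenones derived from dimethylketene, where the quaternary carbon blocks tautomerisation to a phenol and a 6,6-dialkylcyclohexa-2,4-dienone results. Three ring B bonds form (C1–C2 and C3–C4 in the [2+2] step, C1–C6 in the 6π closure); the four-membered ring of 13 is made by cycloaddition and opened again, and no stereocentre survives because the only one on the way, the sp3 ring carbon of 13, is destroyed in the ring opening. The required regiochemistry (siloxy carbon joined to the former C2–H of 4) follows from the polarity match between the electrophilic ketene carbonyl carbon and the nucleophilic β-carbon of the ynol ether. Chemoselectivity rests on the siloxyalkyne being far more nucleophilic than the hindered aryl silyl enol ether, and the competing [1,5]-hydrogen shift of 12 from a methyl group is countered by running concentrated with an excess of the inexpensive 4.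

Step 7
Reactants: 15 5-ethoxy-6,6-dimethyl-3-(triisopropylsilyloxy)-2-[[2,4,6-trimethoxy-3-[1-(triisopropylsilyloxy)ethenyl]phenyl]methyl]cyclohexa-2,4-dien-1-one
Product: 17 2-[(3-acetyl-2,4,6-trimethoxyphenyl)methyl]-3,5-dihydroxy-4,4-dimethylcyclohexa-2,5-dien-1-one, via ethoxy enone 16 (not isolated)
Conditions: n-Bu4NF, THF, 0 °C; then 2 M aq. HCl, rt → 40 °C
Reagents that add atoms: water, O
Why: Fluoride cleaves both silyl enol ethers, returning the aryl methyl ketone and the ring B enol, and aqueous acid then hydrolyses the vinylogous ethyl ester of 16 by addition of water at the ethoxy-bearing carbon and loss of ethanol, so that ring B ends as the enolised trione.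

Step 8
Reactants: 17 2-[(3-acetyl-2,4,6-trimethoxyphenyl)methyl]-3,5-dihydroxy-4,4-dimethylcyclohexa-2,5-dien-1-one
Product: 19 2-acetyl-6-[(3-acetyl-2,4,6-trimethoxyphenyl)methyl]-3,5-dihydroxy-4,4-dimethylcyclohexa-2,5-dien-1-one, via enol acetate 18 (not isolated)
Conditions: CH3COCl, Et3N, CH2Cl2, 0 °C; then DMAP (cat.), rt
Reagents that add atoms: acetyl chloride, CC(=O)Cl
Why: O-acetylation of the acidic trione followed by DMAP-catalysed O-to-C acyl migration (the standard route from cyclic 1,3-diones to 2-acyl-1,3-diones) places the acetyl group on the only ring B carbon that still bears hydrogen between two carbonyl groups and can hold the product as a hydrogen-bonded enol, whichever enol oxygen is acetylated first.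

Step 9
Reactants: 19 2-acetyl-6-[(3-acetyl-2,4,6-trimethoxyphenyl)methyl]-3,5-dihydroxy-4,4-dimethylcyclohexa-2,5-dien-1-one
Product: 20 2-acetyl-6-[(3-acetyl-2,4-dihydroxy-6-methoxyphenyl)methyl]-3,5-dihydroxy-4,4-dimethylcyclohexa-2,5-dien-1-one (CNP0224819.0)
Conditions: BCl3 (excess), CH2Cl2, −78 °C → rt; aq. work-up
Reagents that add atoms: none
Why: Chelation-directed aryl methyl ether cleavage, in which BCl3 held by the aryl ketone oxygen demethylates the ortho methoxy groups through six-membered boron chelates, so both flanking ethers should fall while the para ether, which has no carbonyl neighbour, should remain.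

**Compound list**

1 | isobutyryl chloride | CC(C)C(Cl)=O | starting material
2 | ethoxyacetylene | CCOC#C | starting material
3 | dimethylketene | CC(C)=C=O | intermediate
4 | 3-ethoxy-4,4-dimethylcyclobut-2-en-1-one | CCOC1=CC(=O)C1(C)C | intermediate
5 | 2,4,6-trimethoxyacetophenone | CC(=O)c1c(OC)cc(OC)cc1OC | starting material
6 | methyl 2-(2,4,6-trimethoxyphenyl)acetate | COC(=O)Cc1c(OC)cc(OC)cc1OC | intermediate
7 | methyl 2-(3-acetyl-2,4,6-trimethoxyphenyl)acetate | COC(=O)Cc1c(OC)cc(OC)c(C(C)=O)c1OC | intermediate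
8 | methyl 2-[2,4,6-trimethoxy-3-[1-(triisopropylsilyloxy)ethenyl]phenyl]acetate | COC(=O)Cc1c(OC)cc(OC)c(C(=C)O[Si](C(C)C)(C(C)C)C(C)C)c1OC | intermediate
9 | lithium 1,1-dibromo-3-[2,4,6-trimethoxy-3-[1-(triisopropylsilyloxy)ethenyl]phenyl]prop-1-en-2-olate | [Li+].[O-]C(Cc1c(OC)cc(OC)c(C(=C)O[Si](C(C)C)(C(C)C)C(C)C)c1OC)=C(Br)Br | intermediate
10 | lithium 3-[2,4,6-trimethoxy-3-[1-(triisopropylsilyloxy)ethenyl]phenyl]prop-1-yn-1-olate | [Li+].[O-]C#CCc1c(OC)cc(OC)c(C(=C)O[Si](C(C)C)(C(C)C)C(C)C)c1OC | intermediate
11 | triisopropyl[[3-[2,4,6-trimethoxy-3-[1-(triisopropylsilyloxy)ethenyl]phenyl]prop-1-yn-1-yl]oxy]silane | CC(C)[Si](C(C)C)(C(C)C)OC#CCc1c(OC)cc(OC)c(C(=C)O[Si](C(C)C)(C(C)C)C(C)C)c1OC | intermediate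
12 | 3-ethoxy-4-methylpenta-1,3-dien-1-one (vinylketene) | CCOC(C=C=O)=C(C)C | intermediate
13 | 4-(1-ethoxy-2-methylprop-1-en-1-yl)-3-(triisopropylsilyloxy)-2-[[2,4,6-trimethoxy-3-[1-(triisopropylsilyloxy)ethenyl]phenyl]methyl]cyclobut-2-en-1-one (racemic) | CCOC(=C(C)C)C1C(=O)C(Cc2c(OC)cc(OC)c(C(=C)O[Si](C(C)C)(C(C)C)C(C)C)c2OC)=C1O[Si](C(C)C)(C(C)C)C(C)C | intermediate
14 | (3E)-5-ethoxy-6-methyl-3-(triisopropylsilyloxy)-2-[[2,4,6-trimethoxy-3-[1-(triisopropylsilyloxy)ethenyl]phenyl]methyl]hepta-1,3,5-trien-1-one (dienylketene; ketene and ethoxyalkenyl groups cis on the central double bond) | CCOC(=C(C)C)/C=C(O[Si](C(C)C)(C(C)C)C(C)C)\C(Cc1c(OC)cc(OC)c(C(=C)O[Si](C(C)C)(C(C)C)C(C)C)c1OC)=C=O | intermediate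
15 | 5-ethoxy-6,6-dimethyl-3-(triisopropylsilyloxy)-2-[[2,4,6-trimethoxy-3-[1-(triisopropylsilyloxy)ethenyl]phenyl]methyl]cyclohexa-2,4-dien-1-one | CCOC1=CC(O[Si](C(C)C)(C(C)C)C(C)C)=C(Cc2c(OC)cc(OC)c(C(=C)O[Si](C(C)C)(C(C)C)C(C)C)c2OC)C(=O)C1(C)C | intermediate
16 | 2-[(3-acetyl-2,4,6-trimethoxyphenyl)methyl]-5-ethoxy-3-hydroxy-6,6-dimethylcyclohexa-2,4-dien-1-one | CCOC1=CC(O)=C(Cc2c(OC)cc(OC)c(C(C)=O)c2OC)C(=O)C1(C)C | intermediate
17 | 2-[(3-acetyl-2,4,6-trimethoxyphenyl)methyl]-3,5-dihydroxy-4,4-dimethylcyclohexa-2,5-dien-1-one | COc1cc(OC)c(C(C)=O)c(OC)c1CC1=C(O)C(C)(C)C(O)=CC1=O | intermediate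
18 | 4-[(3-acetyl-2,4,6-trimethoxyphenyl)methyl]-5-hydroxy-6,6-dimethyl-3-oxocyclohexa-1,4-dien-1-yl acetate | COc1cc(OC)c(C(C)=O)c(OC)c1CC1=C(O)C(C)(C)C(OC(C)=O)=CC1=O | intermediate
19 | 2-acetyl-6-[(3-acetyl-2,4,6-trimethoxyphenyl)methyl]-3,5-dihydroxy-4,4-dimethylcyclohexa-2,5-dien-1-one | COc1cc(OC)c(C(C)=O)c(OC)c1CC1=C(O)C(C)(C)C(O)=C(C(C)=O)C1=O | intermediate
20 | 2-acetyl-6-[(3-acetyl-2,4-dihydroxy-6-methoxyphenyl)methyl]-3,5-dihydroxy-4,4-dimethylcyclohexa-2,5-dien-1-one | COc1cc(O)c(C(C)=O)c(O)c1CC1=C(O)C(C)(C)C(O)=C(C(C)=O)C1=O | target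

**Step count and risks**

Total steps: 9 (step 1 for the cyclobutenone, steps 2–5 for the siloxyalkyne, steps 6–9 after the union). Longest linear sequence: 8 steps (5 to 20, steps 2–9).

Most likely to fail, in this order: step 6, step 5, step 9.

Step 6. Bimolecular capture of vinylketene 12 by the limiting alkyne 11 may be outrun by the [1,5]-hydrogen shift from a methyl group to the ketene carbon or by reclosure to 4, leaving 11 to degrade on long heating. The fallback sets out from 11 (with 1 and 2) and comes back at 17; it exchanges the roles of the two fragments. Dimethylketene 3, made from 1 and Et3N as in step 1, should add [2+2] to siloxyalkyne 11 at 0 °C to room temperature (the known ketene–siloxyalkyne cycloaddition) to give the siloxycyclobutenone F1. Thermolysis of F1 in toluene at 80 °C with a large excess of ethoxyacetylene 2, which is cheap and volatile and can serve as co-solvent, should give the regioisomeric bis enol ether dienone F2 by the same kind of cascade. Because F2 and 15 are enol ethers of the same trione, fluoride and aqueous acid as in step 7 should bring F2 to 17.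

Step 5. Enolisation of the arylacetic ester by LiCHBr2 or the amide base may compete with carbonyl addition, and the carbenoid rearrangement may stall, returning ester or giving bromoketone mixtures. The fallback sets out from 8 and comes back at ynolate 10, and so at 11; it makes the ynolate by oxidation of a lithium acetylide instead of by ester homologation. Reduction of 8 with i-Bu2AlH at −78 °C should give the arylacetaldehyde F3, and the Ohira–Bestmann reagent (dimethyl (1-diazo-2-oxopropyl)phosphonate, K2CO3, MeOH) the terminal alkyne F4. Deprotonation of F4 with n-BuLi and oxygen transfer from t-BuOOLi (from t-BuOOH and LiN(SiMe3)2) should give ynolate 10, which is silylated as in step 5.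

Step 9. Once the first phenol is locked in a boron chelate the second flanking ether may resist cleavage, and forcing the reaction may cost the para methyl ether or break the acid-labile bond between the arylmethyl carbon and ring B. The fallback sets out from 7 and comes back at 20; it moves the ether cleavage to an early, robust compound and carries hydrogenolysable ethers instead. Keto ester 7 is demethylated at both ethers flanking the ketone (BCl3, or AlCl3 under forcing conditions that 7 tolerates) to the diphenol F5, and benzylation (BnBr, K2CO3, DMF) gives the bis(benzyl ether) F6. F6 is then taken through the operations of steps 4 to 8, giving in turn the silyl enol ether F7, the siloxyalkyne F8, the dienone F9, the trione F10 and the diacetyl compound F11. Hydrogenolysis of F11 (H2, Pd/C, EtOAc, rt) should give 20 under neutral conditions.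

**Further compounds**

F1 | step 6 | 4,4-dimethyl-3-(triisopropylsilyloxy)-2-[[2,4,6-trimethoxy-3-[1-(triisopropylsilyloxy)ethenyl]phenyl]methyl]cyclobut-2-en-1-one | CC1(C)C(=O)C(Cc2c(OC)cc(OC)c(C(=C)O[Si](C(C)C)(C(C)C)C(C)C)c2OC)=C1O[Si](C(C)C)(C(C)C)C(C)C
F2 | step 6 | 3-ethoxy-6,6-dimethyl-5-(triisopropylsilyloxy)-4-[[2,4,6-trimethoxy-3-[1-(triisopropylsilyloxy)ethenyl]phenyl]methyl]cyclohexa-2,4-dien-1-one | CCOC1=CC(=O)C(C)(C)C(O[Si](C(C)C)(C(C)C)C(C)C)=C1Cc1c(OC)cc(OC)c(C(=C)O[Si](C(C)C)(C(C)C)C(C)C)c1OC
F3 | step 5 | 2-[2,4,6-trimethoxy-3-[1-(triisopropylsilyloxy)ethenyl]phenyl]acetaldehyde | O=CCc1c(OC)cc(OC)c(C(=C)O[Si](C(C)C)(C(C)C)C(C)C)c1OC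
F4 | step 5 | 3-[2,4,6-trimethoxy-3-[1-(triisopropylsilyloxy)ethenyl]phenyl]prop-1-yne | C#CCc1c(OC)cc(OC)c(C(=C)O[Si](C(C)C)(C(C)C)C(C)C)c1OC
F5 | step 9 | methyl 2-(3-acetyl-2,4-dihydroxy-6-methoxyphenyl)acetate | COC(=O)Cc1c(OC)cc(O)c(C(C)=O)c1O
F6 | step 9 | methyl 2-[3-acetyl-2,4-bis(benzyloxy)-6-methoxyphenyl]acetate | COC(=O)Cc1c(OC)cc(OCc2ccccc2)c(C(C)=O)c1OCc1ccccc1
F7 | step 9 | methyl 2-[2,4-bis(benzyloxy)-6-methoxy-3-[1-(triisopropylsilyloxy)ethenyl]phenyl]acetate | COC(=O)Cc1c(OC)cc(OCc2ccccc2)c(C(=C)O[Si](C(C)C)(C(C)C)C(C)C)c1OCc1ccccc1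
F8 | step 9 | [[3-[2,4-bis(benzyloxy)-6-methoxy-3-[1-(triisopropylsilyloxy)ethenyl]phenyl]prop-1-yn-1-yl]oxy]triisopropylsilane | CC(C)[Si](C(C)C)(C(C)C)OC#CCc1c(OC)cc(OCc2ccccc2)c(C(=C)O[Si](C(C)C)(C(C)C)C(C)C)c1OCc1ccccc1
F9 | step 9 | 2-[[2,4-bis(benzyloxy)-6-methoxy-3-[1-(triisopropylsilyloxy)ethenyl]phenyl]methyl]-5-ethoxy-6,6-dimethyl-3-(triisopropylsilyloxy)cyclohexa-2,4-dien-1-one | CCOC1=CC(O[Si](C(C)C)(C(C)C)C(C)C)=C(Cc2c(OC)cc(OCc3ccccc3)c(C(=C)O[Si](C(C)C)(C(C)C)C(C)C)c2OCc2ccccc2)C(=O)C1(C)C
F10 | step 9 | 2-[[3-acetyl-2,4-bis(benzyloxy)-6-methoxyphenyl]methyl]-3,5-dihydroxy-4,4-dimethylcyclohexa-2,5-dien-1-one | COc1cc(OCc2ccccc2)c(C(C)=O)c(OCc2ccccc2)c1CC1=C(O)C(C)(C)C(O)=CC1=O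
F11 | step 9 | 2-acetyl-6-[[3-acetyl-2,4-bis(benzyloxy)-6-methoxyphenyl]methyl]-3,5-dihydroxy-4,4-dimethylcyclohexa-2,5-dien-1-one | COc1cc(OCc2ccccc2)c(C(C)=O)c(OCc2ccccc2)c1CC1=C(O)C(C)(C)C(O)=C(C(C)=O)C1=O
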